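The route rests on cutting two bonds of the eudesmane core: C10–CH3 (C14) and C5–C6. Both sit on a ring A cyclohexenone whose carbonyl is the later C4: the angular methyl is its β-bond and C5–C6 its α-bond. One copper-catalysed asymmetric methyl transfer from Al(CH3)3 to C10 therefore sets the quaternary centre, and the enolate so formed closes ring B on a tethered primary iodide; the C4 ketone then lets C5 settle trans. The precursor is an achiral 3-substituted cyclohex-2-enone carrying a CH2–C(dioxolane)–CH2CH2I chain (C9, C8, C7, C6). The C4 and C8 carbonyls afterwards direct every remaining substituent.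

Key step: step 7

Remark (numbering): from compound 13 on, eudesmane numbering is used (ring A = C1–C5 + C10, ring B = C5–C10, C14 = CH3 on C10, C15 = CH3 on C4, C11–C13 = three-carbon unit on C7). β is the face of the C10 methyl, α the opposite face. The target SMILES is read as 3α-angeloyloxy, 4α-acetoxy (4β-CH3), 5α-H, 7α-OOH (7β-isopropenyl), 10β-CH3, trans-fused.

Remark (assumption): L is the O,O'-(biphenyl-2,2'-diyl) phosphoramidite of bis[(S)-1-(2-naphthyl)ethyl]amine. It is assumed to deliver methyl to the Si face of C10 (giving R); if it gives the opposite hand, its enantiomer is used.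

Step 1
Reactants: 1 3-methoxybenzyl chloride; 2 3-(benzyloxy)propanal
Product: 4 rac-4-(benzyloxy)-1-(3-methoxyphenyl)butan-2-ol, via 3-methoxybenzylmagnesium chloride 3 (not isolated)
Conditions: Mg, Et2O, rt (slow addition of 1); then 2, −78 → 0 °C; aq. NH4Cl
Reagents that add atoms: none
Why: Grignard formation followed by 1,2-addition of the benzylic organomagnesium reagent to the aldehyde should proceed cleanly at low temperature; the new carbinol centre forms as a racemate and is removed in step 2.

Step 2
Reactants: 4 rac-4-(benzyloxy)-1-(3-methoxyphenyl)butan-2-ol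
Product: 5 4-(benzyloxy)-1-(3-methoxyphenyl)butan-2-one
Conditions: Dess–Martin periodinane, NaHCO3, CH2Cl2, 0 °C → rt
Reagents that add atoms: none
Why: Dess–Martin oxidation of the secondary alcohol runs under buffered, non-basic conditions, so the β-benzyloxy ketone should not eliminate benzyl alcohol.

Step 3
Reactants: 5 4-(benzyloxy)-1-(3-methoxyphenyl)butan-2-one; 6 ethylene glycol
Product: 7 2-[2-(benzyloxy)ethyl]-2-(3-methoxybenzyl)-1,3-dioxolane
Conditions: TsOH·H2O (cat.), benzene, reflux, Dean–Stark
Reagents that add atoms: none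
Why: Acid-catalysed ketalisation with azeotropic removal of water is reliable for an unhindered dialkyl ketone, and the benzyl ether tolerates the acid.

Step 4
Reactants: 7 2-[2-(benzyloxy)ethyl]-2-(3-methoxybenzyl)-1,3-dioxolane
Product: 8 2-{2-[(5-methoxycyclohexa-1,4-dien-1-yl)methyl]-1,3-dioxolan-2-yl}ethan-1-ol
Conditions: Li, NH3 (l), THF, t-BuOH, −78 → −33 °C; NH4Cl
Reagents that add atoms: none
Why: Birch reduction of the 1,3-disubstituted anisole should give the 1-methoxy-5-alkylcyclohexa-1,4-diene with both donor-bearing carbons left sp2, while the same dissolving-metal conditions cleave the benzyl ether reductively; the dioxolane is inert.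

Step 5
Reactants: 8 2-{2-[(5-methoxycyclohexa-1,4-dien-1-yl)methyl]-1,3-dioxolan-2-yl}ethan-1-ol
Product: 10 3-{[2-(2-hydroxyethyl)-1,3-dioxolan-2-yl]methyl}cyclohex-2-en-1-one, via β,γ-unsaturated ketone 9 (not isolated)
Conditions: (CO2H)2, THF/H2O, 0 °C → rt; then DBU (0.2 equiv), CH2Cl2, rt
Reagents that add atoms: water, O
Why: Mild acid hydrolysis of the enol ether is far faster than that of the dioxolane and gives the β,γ-enone, which a catalytic amidine base moves into conjugation through the dienolate (thermodynamic isomerisation).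

Step 6
Reactants: 10 3-{[2-(2-hydroxyethyl)-1,3-dioxolan-2-yl]methyl}cyclohex-2-en-1-one
Product: 11 3-{[2-(2-iodoethyl)-1,3-dioxolan-2-yl]methyl}cyclohex-2-en-1-one
Conditions: I2, PPh3, imidazole, CH2Cl2, 0 °C → rt, dark
Reagents that add atoms: iodine, II
Why: Appel-type iodination (alkoxyphosphonium iodide, SN2 by iodide) converts the primary alcohol under buffered neutral conditions that leave ketal and enone untouched.

Step 7
Reactants: 11 3-{[2-(2-iodoethyl)-1,3-dioxolan-2-yl]methyl}cyclohex-2-en-1-one; 12 trimethylaluminium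
Product: 16 (4aR,8aR)-6,6-(ethylenedioxy)-4a-methyloctahydronaphthalen-1(2H)-one [8,8-ethylenedioxy-11,12,13,15-tetranoreudesman-4-one; 5α-H; 10β-CH3; trans-fused], via dimethylaluminium enolate 13 (not isolated), via lithium aluminate enolate 14 (not isolated), via cis-fused ketone 15 (not isolated)
Conditions: Cu(O2CC4H3S) (copper thiophene-2-carboxylate, 5 mol %), L (10 mol %), 12 (1.3 equiv), Et2O, −30 °C; then MeLi (1.3 equiv), THF/DMPU, −30 → 20 °C; then MeOH, NaOMe, 20 °C; aq. potassium sodium tartrate
Reagents that add atoms: none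
Why: A chiral methylcopper–phosphoramidite species formed from 12 adds CH3 to C10 of the aluminium-activated enone (conjugate addition through a copper π-complex and reductive elimination) and leaves the regiodefined C4–C5 dimethylaluminium enolate 13; MeLi converts it into the more nucleophilic lithium aluminate 14, whose C5 displaces iodide from C6 by SN2. The closest known reaction type is the copper-catalysed asymmetric conjugate addition of trialkylaluminium reagents to 3-substituted cyclohex-2-enones with alkylative trapping of the enolate, run here intramolecularly as a Michael-initiated ring closure. Ring B closes in the 6-exo-tet mode, the enolate double bond lying exocyclic to the new ring. C10 is set by the ligand (reagent control, methyl to the Si face of the prochiral β-carbon, giving R); C5 is set by the substrate, since the kinetic closure through a chair having the tether axial should give mainly the cis-fused ketone 15 and NaOMe then equilibrates C5 through the C4 enolate to the trans-fused ketone 16, expected to be the more stable epimer. The step needs 1,4- over 1,2-addition, C- over O-alkylation and cyclisation over protonation or intermolecular alkylation; copper catalysis, the six-membered transition state onto an unhindered primary iodide and the donor solvent (which also tames residual AlMe3 toward the new ketone) should secure these, and any cis isomer left at equilibrium is separated and resubmitted to base.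

Step 8
Reactants: 16 (4aR,8aR)-6,6-(ethylenedioxy)-4a-methyloctahydronaphthalen-1(2H)-one
Product: 18 8,8-ethylenedioxy-11,12,13,15-tetranoreudesm-3-en-4-yl trifluoromethanesulfonate (5α-H; 10β-CH3), via potassium enolate 17 (not isolated)
Conditions: KN(SiMe3)2, THF, −78 °C; then PhNTf2, −78 → 0 °C
Reagents that add atoms: N-phenylbis(trifluoromethanesulfonimide), O=S(=O)(N(c1ccccc1)S(=O)(=O)C(F)(F)F)C(F)(F)F
Why: Kinetic deprotonation by the hindered amide takes a C3 methylene proton in preference to the C5 methine next to quaternary C10, and O-sulfonylation of the enolate gives the C3=C4 enol triflate without touching the C5 stereocentre.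

Step 9
Reactants: 18 8,8-ethylenedioxy-11,12,13,15-tetranoreudesm-3-en-4-yl trifluoromethanesulfonate
Product: 20 (4aR,8aR)-5,8a-dimethyl-3,4,4a,7,8,8a-hexahydronaphthalen-2(1H)-one [11,12,13-trinoreudesm-3-en-8-one; 5α-H; 10β-CH3], via ketal olefin 19 (not isolated)
Conditions: MeMgBr, Fe(acac)3 (5 mol %), THF/NMP, −30 → 0 °C; then 1 M HCl, THF, rt
Reagents that add atoms: methylmagnesium bromide, C[Mg]Br; water, O
Why: Iron-catalysed cross-coupling (Kochi type) of the alkenyl triflate and the methyl Grignard reagent installs C15 on C4 and fixes the double bond at C3–C4, and dilute acid then hydrolyses the dioxolane; no stereocentre is affected.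

Step 10
Reactants: 20 11,12,13-trinoreudesm-3-en-8-one; 21 acetone
Product: 24 11-hydroxyeudesm-3-en-8-one (5α-H; 7α-H; 10β-CH3), via lithium enolate 22 (not isolated), via chlorozinc enolate 23 (not isolated)
Conditions: LiN(i-Pr)2, THF, −78 °C; ZnCl2, −78 °C; then 21, −78 → −40 °C; aq. NH4Cl
Reagents that add atoms: none
Why: Kinetic enolisation goes to C7 because C9 is neopentylic (flanked by quaternary C10), and the zinc enolate undergoes aldol addition to acetone with little proton transfer; the side chain should settle equatorial (7β), and this centre is erased in step 11.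

Step 11
Reactants: 24 11-hydroxyeudesm-3-en-8-one
Product: 26 eudesma-3,7(11)-dien-8-one (5α-H; 10β-CH3), via tertiary mesylate 25 (not isolated)
Conditions: MsCl, Et3N, CH2Cl2, 0 °C; then DBU, rt
Reagents that add atoms: none
Why: Mesylation of the tertiary alcohol through sulfene followed by E1cB elimination via the C7 enolate should give the conjugated, tetrasubstituted C7=C11 enone.

Step 12
Reactants: 26 eudesma-3,7(11)-dien-8-one
Product: 27 3α,4α-dihydroxyeudesm-7(11)-en-8-one (4β-CH3; 5α-H; 10β-CH3)
Conditions: OsO4 (2 mol %), N-methylmorpholine N-oxide, acetone/H2O, rt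
Reagents that add atoms: osmium tetroxide, O=[Os](=O)(=O)=O; N-methylmorpholine N-oxide, C[N+]1([O-])CCOCC1; water, O
Why: Upjohn dihydroxylation: the electrophilic oxidant should choose the electron-rich trisubstituted C3=C4 bond over the tetrasubstituted enone bond and add suprafacially from the α face, away from the axial C10 methyl, which sets C3 (α-OH) and C4 (α-OH, β-CH3) together.

Step 13
Reactants: 27 3α,4α-dihydroxyeudesm-7(11)-en-8-one; 28 angelic acid [(Z)-2-methylbut-2-enoic acid]
Product: 30 3α-angeloyloxy-4α-hydroxyeudesm-7(11)-en-8-one, via mixed anhydride 29 (not isolated)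
Conditions: 28, 2,4,6-Cl3C6H2COCl, Et3N, toluene, rt; then 27, toluene, 80 °C
Reagents that add atoms: none
Why: Yamaguchi esterification via the mixed anhydride acylates the secondary 3α-hydroxyl selectively (the tertiary 4α-hydroxyl is too hindered), and running it without a nucleophilic catalyst should keep the Z geometry of the angelate.

Step 14
Reactants: 30 3α-angeloyloxy-4α-hydroxyeudesm-7(11)-en-8-one
Product: 31 4α-acetoxy-3α-angeloyloxyeudesm-7(11)-en-8-one
Conditions: Ac2O, Sc(OTf)3 (2 mol %), MeCN, −20 °C
Reagents that add atoms: acetic anhydride, CC(=O)OC(C)=O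
Why: Lewis acid-catalysed acetylation is a reliable way to esterify a hindered tertiary alcohol at low temperature; the C4–O bond is not broken, so its configuration is retained, and the absence of amine nucleophiles protects the angelate.

Step 15
Reactants: 31 4α-acetoxy-3α-angeloyloxyeudesm-7(11)-en-8-one
Product: 32 4α-acetoxy-3α-angeloyloxy-8-(trimethylsilyloxy)eudesma-7,11-diene
Conditions: TMSOTf, Et3N, CH2Cl2, 0 °C; pentane, filtration (non-aqueous work-up), used crude
Reagents that add atoms: trimethylsilyl trifluoromethanesulfonate, C[Si](C)(C)OS(=O)(=O)C(F)(F)F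
Why: Soft enolisation: O-silylation of the enone gives a silyloxyallyl cation and the amine removes a proton from the exposed C12 methyl rather than from neopentylic C9, giving the linearly conjugated dienol ether as known for other 2-isopropylidenecyclohexanones and steroidal enones.

Step 16
Reactants: 32 4α-acetoxy-3α-angeloyloxy-8-(trimethylsilyloxy)eudesma-7,11-diene
Product: 34 4α-acetoxy-3α-angeloyloxy-7α-hydroperoxyeudesm-11-en-8-one (5α-H; 10β-CH3; target CNP0360871.1), via trimethylsilyl peroxide 33 (not isolated)
Conditions: O2, tetraphenylporphyrin (cat.), hν (visible), CH2Cl2, −78 °C; then MeOH, −78 → 0 °C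
Reagents that add atoms: dioxygen, O=O
Why: Photooxygenation of a silyl enol ether (silyl-ene reaction of singlet oxygen): oxygen bonds to the nucleophilic C7 while silicon migrates to the outer peroxy oxygen, attack should come axially from the α face opposite the C10 methyl (as for a steroid-type 2-ene) to give 7α-OO and an equatorial isopropenyl group, and methanolysis frees the hydroperoxide, the angelate and isopropenyl double bonds being far less reactive toward singlet oxygen.

Compound list
1 | 3-methoxybenzyl chloride | COc1cccc(CCl)c1 | starting material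
2 | 3-(benzyloxy)propanal | O=CCCOCc1ccccc1 | starting material
3 | 3-methoxybenzylmagnesium chloride | COc1cccc(C[Mg]Cl)c1 | intermediate
4 | rac-4-(benzyloxy)-1-(3-methoxyphenyl)butan-2-ol | COc1cccc(CC(O)CCOCc2ccccc2)c1 | intermediate
5 | 4-(benzyloxy)-1-(3-methoxyphenyl)butan-2-one | COc1cccc(CC(=O)CCOCc2ccccc2)c1 | intermediate
6 | ethylene glycol | OCCO | starting material
7 | 2-[2-(benzyloxy)ethyl]-2-(3-methoxybenzyl)-1,3-dioxolane | COc1cccc(CC2(CCOCc3ccccc3)OCCO2)c1 | intermediate
8 | 2-{2-[(5-methoxycyclohexa-1,4-dien-1-yl)methyl]-1,3-dioxolan-2-yl}ethan-1-ol | COC1=CCC=C(CC2(CCO)OCCO2)C1 | intermediate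
9 | 3-{[2-(2-hydroxyethyl)-1,3-dioxolan-2-yl]methyl}cyclohex-3-en-1-one | O=C1CCC=C(CC2(CCO)OCCO2)C1 | intermediate
10 | 3-{[2-(2-hydroxyethyl)-1,3-dioxolan-2-yl]methyl}cyclohex-2-en-1-one | O=C1C=C(CC2(CCO)OCCO2)CCC1 | intermediate
11 | 3-{[2-(2-iodoethyl)-1,3-dioxolan-2-yl]methyl}cyclohex-2-en-1-one | O=C1C=C(CC2(CCI)OCCO2)CCC1 | intermediate
12 | trimethylaluminium | C[Al](C)C | starting material
13 | dimethyl{[(3R)-3-{[2-(2-iodoethyl)-1,3-dioxolan-2-yl]methyl}-3-methylcyclohex-1-en-1-yl]oxy}alumane | C[Al](C)OC1=C[C@@](C)(CC2(CCI)OCCO2)CCC1 | intermediate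
14 | lithium trimethyl{[(3R)-3-{[2-(2-iodoethyl)-1,3-dioxolan-2-yl]methyl}-3-methylcyclohex-1-en-1-yl]oxy}aluminate | [Li+].C[Al-](C)(C)OC1=C[C@@](C)(CC2(CCI)OCCO2)CCC1 | intermediate
15 | (4aR,8aS)-6,6-(ethylenedioxy)-4a-methyloctahydronaphthalen-1(2H)-one (cis-fused, 5β-H, 10β-CH3) | C1C[C@H]2[C@](C)(CCCC2=O)CC13OCCO3 | intermediate
16 | (4aR,8aR)-6,6-(ethylenedioxy)-4a-methyloctahydronaphthalen-1(2H)-one (trans-fused, 5α-H, 10β-CH3) | C1C[C@@H]2[C@](C)(CCCC2=O)CC13OCCO3 | intermediate
17 | potassium C3–C4 enolate of 16 | C1C[C@@H]2[C@](C)(CCC=C2[O-])CC13OCCO3.[K+] | intermediate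
18 | 8,8-ethylenedioxy-11,12,13,15-tetranoreudesm-3-en-4-yl trifluoromethanesulfonate (5α-H, 10β-CH3) | C1C[C@@H]2[C@](C)(CCC=C2OS(=O)(=O)C(F)(F)F)CC13OCCO3 | intermediate
19 | 8,8-ethylenedioxy-11,12,13-trinoreudesm-3-ene (5α-H, 10β-CH3) | C1C[C@@H]2[C@](C)(CCC=C2C)CC13OCCO3 | intermediate
20 | (4aR,8aR)-5,8a-dimethyl-3,4,4a,7,8,8a-hexahydronaphthalen-2(1H)-one (11,12,13-trinoreudesm-3-en-8-one) | C1C[C@@H]2[C@](C)(CCC=C2C)CC1=O | intermediate
21 | acetone | CC(C)=O | starting material
22 | lithium C7–C8 enolate of 20 | C1C[C@@H]2[C@](C)(CCC=C2C)CC=1[O-].[Li+] | intermediate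
23 | chlorozinc C7–C8 enolate of 20 | C1C[C@@H]2[C@](C)(CCC=C2C)CC=1O[Zn]Cl | intermediate
24 | 11-hydroxyeudesm-3-en-8-one (5α-H, 7α-H, 10β-CH3) | CC(C)(O)[C@H]1C[C@@H]2[C@](C)(CCC=C2C)CC1=O | intermediate
25 | 11-(methylsulfonyloxy)eudesm-3-en-8-one (5α-H, 7α-H, 10β-CH3) | CC(C)(OS(C)(=O)=O)[C@H]1C[C@@H]2[C@](C)(CCC=C2C)CC1=O | intermediate
26 | eudesma-3,7(11)-dien-8-one (5α-H, 10β-CH3) | CC(C)=C1C[C@@H]2[C@](C)(CCC=C2C)CC1=O | intermediate
27 | 3α,4α-dihydroxyeudesm-7(11)-en-8-one (4β-CH3, 5α-H, 10β-CH3) | CC(C)=C1C[C@@H]2[C@](C)(CC[C@@H](O)[C@@]2(C)O)CC1=O | intermediate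
28 | angelic acid, (Z)-2-methylbut-2-enoic acid | C/C=C(C)\C(=O)O | starting material
29 | (Z)-2-methylbut-2-enoic 2,4,6-trichlorobenzoic anhydride | C/C=C(C)\C(=O)OC(=O)c1c(Cl)cc(Cl)cc1Cl | intermediate
30 | 3α-angeloyloxy-4α-hydroxyeudesm-7(11)-en-8-one | CC(C)=C1C[C@@H]2[C@](C)(CC[C@@H](OC(=O)/C(C)=C\C)[C@@]2(C)O)CC1=O | intermediate
31 | 4α-acetoxy-3α-angeloyloxyeudesm-7(11)-en-8-one | CC(C)=C1C[C@@H]2[C@](C)(CC[C@@H](OC(=O)/C(C)=C\C)[C@@]2(C)OC(C)=O)CC1=O | intermediate
32 | 4α-acetoxy-3α-angeloyloxy-8-(trimethylsilyloxy)eudesma-7,11-diene | C=C(C)C1C[C@@H]2[C@](C)(CC[C@@H](OC(=O)/C(C)=C\C)[C@@]2(C)OC(C)=O)CC=1O[Si](C)(C)C | intermediate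
33 | 4α-acetoxy-3α-angeloyloxy-7α-(trimethylsilylperoxy)eudesm-11-en-8-one | C=C(C)[C@@]1(OO[Si](C)(C)C)C[C@@H]2[C@](C)(CC[C@@H](OC(=O)/C(C)=C\C)[C@@]2(C)OC(C)=O)CC1=O | intermediate
34 | 4α-acetoxy-3α-angeloyloxy-7α-hydroperoxyeudesm-11-en-8-one (5α-H, 10β-CH3) | C=C(C)[C@@]1(OO)C[C@@H]2[C@](C)(CC[C@@H](OC(=O)/C(C)=C\C)[C@@]2(C)OC(C)=O)CC1=O | target

Total step count: 16. Longest linear sequence: 16 steps (1 → 34); 2, 6, 12, 21 and 28 are commercial inputs.

Steps most likely to fail

Step 7. The aluminate may alkylate too slowly, so that the enolate is merely protonated on work-up. Residual methylaluminium species may add to the newly formed ketone, or coordination of the ketal to aluminium may erode facial selectivity at C10. Fallback (sets out from 11, comes back at 16): the conjugate addition is run by itself and the aluminium enolate is silylated (TMSOTf, Et3N, −30 → 0 °C) to give the trimethylsilyl enol ether F1, which is isolated free of aluminium. Ring B is then closed in a separate fluoride-promoted intramolecular alkylation (anhydrous benzyltrimethylammonium fluoride, THF, 4 Å sieves). NaOMe/MeOH equilibration of the resulting mixture of 15 and 16 leads to 16. The enantioselective step and the ring closure can then be optimised independently.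

Step 16. Singlet oxygen may add across the 2-silyloxydiene in a [4+2] sense or react in an ene mode at another double bond, and the tertiary allylic hydroperoxide may undergo Hock-type cleavage on work-up. Fallback (sets out from 32, comes back at 34): an anionic pathway using ground-state oxygen. Compound 32 is desilylated by anhydrous benzyltrimethylammonium fluoride in THF at −78 °C under dry O2 to give the benzyltrimethylammonium dienolate F2. This should autoxidise at C7 (enolate oxygenation, axial attack on the α face) to the benzyltrimethylammonium 7α-peroxide F3, and acetic acid at −78 °C then gives 34.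

Step 13. The angelate may isomerise to the tiglate (Z → E) during activation, and acylation of the axial, hindered 3α-hydroxyl may be slow. Fallback (sets out from 27, comes back at 30): the Z double bond is built on the ester. Compound 27 is acylated with 2-[bis(2,2,2-trifluoroethoxy)phosphoryl]propanoic acid (EDC·HCl, DMAP, CH2Cl2) to give the 3α-phosphonopropanoate F4. Still–Gennari olefination of this ester using acetaldehyde (KN(SiMe3)2, 18-crown-6, THF, −78 °C) should give angelate 30 under kinetic Z control.

Further compounds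
F1 | step 7 | {[(3R)-3-{[2-(2-iodoethyl)-1,3-dioxolan-2-yl]methyl}-3-methylcyclohex-1-en-1-yl]oxy}trimethylsilane | C[Si](C)(C)OC1=C[C@@](C)(CC2(CCI)OCCO2)CCC1
F2 | step 16 | benzyltrimethylammonium 4α-acetoxy-3α-angeloyloxyeudesma-7,11-dien-8-olate | C=C(C)C1C[C@@H]2[C@](C)(CC[C@@H](OC(=O)/C(C)=C\C)[C@@]2(C)OC(C)=O)CC=1[O-].C[N+](C)(C)Cc1ccccc1
F3 | step 16 | benzyltrimethylammonium 4α-acetoxy-3α-angeloyloxy-8-oxoeudesm-11-en-7α-yl peroxide | C=C(C)[C@@]1(O[O-])C[C@@H]2[C@](C)(CC[C@@H](OC(=O)/C(C)=C\C)[C@@]2(C)OC(C)=O)CC1=O.C[N+](C)(C)Cc1ccccc1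
F4 | step 13 | 3α-{2-[bis(2,2,2-trifluoroethoxy)phosphoryl]propanoyloxy}-4α-hydroxyeudesm-7(11)-en-8-one (epimers at the phosphonate carbon) | CC(C)=C1C[C@@H]2[C@](C)(CC[C@@H](OC(=O)C(C)P(=O)(OCC(F)(F)F)OCC(F)(F)F)[C@@]2(C)O)CC1=O
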